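**Retrosynthetic overview**

1. The target comes from its pentabenzyl ether by hydrogenolysis. The flavanone heterocycle (O1–C2, with C2 = S) is closed last on a biaryl flavone aldehyde by Knoevenagel condensation with a phloroacetophenone-derived tert-butyl aroylacetate, thiourea-catalysed oxa-Michael addition and decarboxylation.
2. The flavone pyranone (C4a–C4, C4–C3, O1–C2 and the anisyl group) is made in one carbonylative Sonogashira annulation of an iodoresorcinol, CO and 4-ethynylanisole.
3. Feature: in flavone ring A the biaryl carbon C8 lies between C7–OH and C8a–O1. With O5 benzylated, the 2-aryl-5-benzyloxyresorcinol has a mirror plane through C2 and C5, so its two free ring carbons are equivalent, mono-iodination gives a single iodide, and only the aryl-flanked hydroxyl can close ring C. The 8-aryl pattern is therefore built in.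
4. The biaryl bond (flavone C8 to flavanone C3') is formed first, by directed ortho-metalation and Negishi coupling of 1-benzyloxy-3,5-bis(methoxymethoxy)benzene with the dioxolane of 4-benzyloxy-3-iodobenzaldehyde. The MOM and acetal groups are then removed without Brønsted acid.
5. Ring order: biaryl, then flavone ring C, then flavanone ring C.

Key step: step 8

Assumption: of the two pseudoenantiomeric cinchona thioureas, the quinidine-derived one is written as the catalyst leading to the 2S flavanone; if the first run shows the opposite sense of induction, the quinine-derived catalyst is used under the same conditions.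

**Route**

Step 1
Reactants: 1 phloroglucinol
Product: 2 3,5-bis(methoxymethoxy)phenol
Conditions: MOMCl (2.0 equiv), i-Pr2NEt, DMF–CH2Cl2, 0 °C to rt; chromatography
Reagents that add atoms: chloromethyl methyl ether, COCCl
Why: O-alkylation of the phenol (Williamson-type ether synthesis) with the hard electrophile MOMCl should give the bis-ether as the main component of a statistical mixture, from which it is separated while the mono-ether is recycled.

Step 2
Reactants: 2 3,5-bis(methoxymethoxy)phenol
Product: 3 1-benzyloxy-3,5-bis(methoxymethoxy)benzene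
Conditions: BnBr, K2CO3, DMF, rt
Reagents that add atoms: benzyl bromide, BrCc1ccccc1
Why: Williamson ether synthesis on the one remaining phenol installs the benzyl cap on the oxygen that becomes O5 of the flavone.

Step 3
Reactants: 4 4-hydroxy-3-iodobenzaldehyde
Product: 5 4-benzyloxy-3-iodobenzaldehyde
Conditions: BnBr, K2CO3, DMF, rt
Reagents that add atoms: benzyl bromide, BrCc1ccccc1
Why: Williamson ether synthesis; the phenol para to the formyl group is acidic and should alkylate cleanly.

Step 4
Reactants: 5 4-benzyloxy-3-iodobenzaldehyde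
Product: 6 2-(4-benzyloxy-3-iodophenyl)-1,3-dioxolane
Conditions: ethylene glycol, p-TsOH (cat.), toluene, reflux, azeotropic removal of water
Reagents that add atoms: ethylene glycol, OCCO
Why: Acid-catalysed acetalisation driven by water removal masks the formyl group against the organometallic reagents of step 5.

Step 5
Reactants: 3 1-benzyloxy-3,5-bis(methoxymethoxy)benzene; 6 2-(4-benzyloxy-3-iodophenyl)-1,3-dioxolane
Product: 9 2-{4-benzyloxy-3-[4-benzyloxy-2,6-bis(methoxymethoxy)phenyl]phenyl}-1,3-dioxolane, via aryllithium 7 (not isolated), via arylzinc chloride 8 (not isolated)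
Conditions: n-BuLi, TMEDA, THF, 0 °C; ZnCl2, 0 °C to rt; then 6, Pd2(dba)3 (2 mol %), SPhos (8 mol %), THF, 60 °C
Reagents that add atoms: none
Why: Directed ortho-metalation should occur at C2 between the two OMOM groups (the only site activated by two chelating acetal ethers, with benzylic deprotonation not competitive for n-BuLi at 0 °C), transmetalation gives the arylzinc chloride, and a Negishi coupling with SPhos-ligated zerovalent palladium joins the tri-ortho-substituted biaryl while the dioxolane shields the formyl carbon.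

Step 6
Reactants: 9 2-{4-benzyloxy-3-[4-benzyloxy-2,6-bis(methoxymethoxy)phenyl]phenyl}-1,3-dioxolane
Product: 10 4-benzyloxy-3-(4-benzyloxy-2,6-dihydroxyphenyl)benzaldehyde
Conditions: TMSOTf (6 equiv), 2,2'-bipyridyl (9 equiv), CH2Cl2–MeCN, 0 °C to rt; then H2O, rt
Reagents that add atoms: water, O
Why: Silyl triflate/2,2'-bipyridyl dealkylation converts the aryl MOM ethers into aryl trimethylsilyl ethers and the dioxolane into a pyridinium N,O-acetal, all hydrolysed by water, so both phenols and the aldehyde are freed without Brønsted acid, under which the liberated phloroglucinol-type ring would condense with the formyl group (acid-catalysed hydroxyalkylation).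

Step 7
Reactants: 10 4-benzyloxy-3-(4-benzyloxy-2,6-dihydroxyphenyl)benzaldehyde
Product: 11 4-benzyloxy-3-(4-benzyloxy-2,6-dihydroxy-3-iodophenyl)benzaldehyde
Conditions: NIS (1.0 equiv), MeCN, −30 to 0 °C, dark
Reagents that add atoms: N-iodosuccinimide, O=C1CCC(=O)N1I
Why: Electrophilic aromatic iodination; the two free carbons of the resorcinol ring are equivalent by symmetry and far more electron-rich than the formyl-bearing ring, and one equivalent of NIS at low temperature should hold the reaction at the mono-iodide, which is used at once.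

Step 8
Reactants: 11 4-benzyloxy-3-(4-benzyloxy-2,6-dihydroxy-3-iodophenyl)benzaldehyde; 12 4-ethynylanisole
Product: 15 4-benzyloxy-3-[5-benzyloxy-7-hydroxy-2-(4-methoxyphenyl)-4-oxo-4H-chromen-8-yl]benzaldehyde, via ortho-hydroxyaryl ynone 13 (not isolated), via enaminone 14 (not isolated)
Conditions: 12 (1.5 equiv), PdCl2(PPh3)2 (5 mol %), CO (5 bar), Et2NH–DMF 1:1, 70 °C
Reagents that add atoms: carbon monoxide, [C-]#[O+]
Why: Zerovalent palladium, formed in situ from PdCl2(PPh3)2, inserts into the only C–I bond of 11, CO insertion gives an aroylpalladium species, and coupling with the amine-deprotonated alkyne releases ynone 13 (a copper-free carbonylative Sonogashira coupling). Diethylamine then adds to the ynone to give enaminone 14, and the neighbouring phenol displaces the amine by addition–elimination, so the pyranone closes in the 6-endo sense (formally 6-endo-dig on the ynone) and the 5-exo path to the aurone is shut off. The closest known reaction type is the palladium-catalysed carbonylative annulation of 2-iodophenols with terminal arylacetylenes in a secondary amine to give flavones. No stereocentre is formed. The step needs flavone over aurone (secured by the secondary amine), 8-aryl over 6-aryl (secured by the substrate, since the iodinated carbon has the benzyl-capped oxygen on one side and only the aryl-flanked hydroxyl on the other), and carbonylative over direct coupling (secured by CO pressure and the absence of copper salts, which also prevents aldehyde–amine–alkyne coupling at the formyl group). The hydroxyl para to the new carbonyl cannot reach the ynone and remains as the 7-OH.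

Step 9
Reactants: 15 4-benzyloxy-3-[5-benzyloxy-7-hydroxy-2-(4-methoxyphenyl)-4-oxo-4H-chromen-8-yl]benzaldehyde
Product: 16 4-benzyloxy-3-[5,7-bis(benzyloxy)-2-(4-methoxyphenyl)-4-oxo-4H-chromen-8-yl]benzaldehyde
Conditions: BnBr, K2CO3, DMF, 40 °C
Reagents that add atoms: benzyl bromide, BrCc1ccccc1
Why: Williamson ether synthesis on the acidic 7-hydroxyl (a vinylogous acid), capped so that it cannot protonate the basic site of the bifunctional catalyst in step 13.

Step 10
Reactants: 17 2,4,6-trihydroxyacetophenone
Product: 18 1-[2,4-bis(benzyloxy)-6-hydroxyphenyl]ethanone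
Conditions: BnBr (2.1 equiv), K2CO3, DMF, rt
Reagents that add atoms: benzyl bromide, BrCc1ccccc1
Why: Williamson ether synthesis that should stop at the dibenzyl ether, because one ortho hydroxyl is hydrogen-bonded to the acetyl carbonyl and is much less nucleophilic.

Step 11
Reactants: 18 1-[2,4-bis(benzyloxy)-6-hydroxyphenyl]ethanone
Product: 19 tert-butyl 3-[2,4-bis(benzyloxy)-6-hydroxyphenyl]-3-oxopropanoate
Conditions: LiHMDS (3.3 equiv), THF, −78 °C; Boc2O (1.1 equiv), −78 to 0 °C; aq. NH4Cl
Reagents that add atoms: di-tert-butyl dicarbonate, CC(C)(C)OC(=O)OC(=O)OC(C)(C)C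
Why: Claisen-type C-acylation of the ketone enolate of the phenoxide–enolate dianion by Boc2O, the third equivalent of base taking up the acidic β-ketoester; any carbonate formed at the phenoxide oxygen would be carried to carbon by a Baker–Venkataraman type acyl shift.

Step 12
Reactants: 16 4-benzyloxy-3-[5,7-bis(benzyloxy)-2-(4-methoxyphenyl)-4-oxo-4H-chromen-8-yl]benzaldehyde; 19 tert-butyl 3-[2,4-bis(benzyloxy)-6-hydroxyphenyl]-3-oxopropanoate
Product: 20 tert-butyl 2-[2,4-bis(benzyloxy)-6-hydroxybenzoyl]-3-{4-benzyloxy-3-[5,7-bis(benzyloxy)-2-(4-methoxyphenyl)-4-oxo-4H-chromen-8-yl]phenyl}prop-2-enoate (alkene geometry not defined)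
Conditions: piperidine (20 mol %), AcOH (20 mol %), 4 Å molecular sieves, toluene, rt
Reagents that add atoms: none
Why: Knoevenagel condensation under piperidinium acetate catalysis with removal of water; the bulky tert-butyl ester and the hydrogen-bonded phenol slow the uncatalysed ring closure, so the alkylidene should be isolable and is used without delay.

Step 13
Reactants: 20 tert-butyl 2-[2,4-bis(benzyloxy)-6-hydroxybenzoyl]-3-{4-benzyloxy-3-[5,7-bis(benzyloxy)-2-(4-methoxyphenyl)-4-oxo-4H-chromen-8-yl]phenyl}prop-2-enoate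
Product: 22 (2S)-5,7-bis(benzyloxy)-2-{4-benzyloxy-3-[5,7-bis(benzyloxy)-2-(4-methoxyphenyl)-4-oxo-4H-chromen-8-yl]phenyl}chroman-4-one, via flavanone tert-butyl ester 21 (not isolated)
Conditions: 9-amino-9-deoxy-epi-quinidine-derived 3,5-bis(trifluoromethyl)phenyl thiourea (10 mol %), toluene, −25 °C; then p-TsOH·H2O, 80 °C
Reagents that add atoms: none
Why: Intramolecular oxa-Michael addition (6-endo-trig) under bifunctional catalysis, in which the thiourea binds the β-ketoester and the quinuclidine activates the phenol so that the oxygen attacks one face of the alkylidene and sets C2 as S under catalyst control, after which acid-mediated loss of isobutene and decarboxylation remove the C3 ester without touching C2.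

Step 14
Reactants: 22 (2S)-5,7-bis(benzyloxy)-2-{4-benzyloxy-3-[5,7-bis(benzyloxy)-2-(4-methoxyphenyl)-4-oxo-4H-chromen-8-yl]phenyl}chroman-4-one
Product: 23 2,3-dihydropodocarpusflavone A, (2S)-2-{3-[5,7-dihydroxy-2-(4-methoxyphenyl)-4-oxo-4H-chromen-8-yl]-4-hydroxyphenyl}-5,7-dihydroxychroman-4-one
Conditions: H2 (1 atm), Pd/C (10 %), THF–MeOH, rt
Reagents that add atoms: none
Why: Heterogeneous hydrogenolysis of the five benzyl aryl ethers under neutral conditions should leave the methyl ether, the flavone C2=C3 bond and both carbonyl groups intact and provides no base that could open the flavanone and racemise C2; the reaction is stopped as soon as the last benzyl group is gone.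

**Compound list**

1 | phloroglucinol | Oc1cc(O)cc(O)c1 | starting material
2 | 3,5-bis(methoxymethoxy)phenol | COCOc1cc(O)cc(OCOC)c1 | intermediate
3 | 1-benzyloxy-3,5-bis(methoxymethoxy)benzene | COCOc1cc(OCc2ccccc2)cc(OCOC)c1 | intermediate
4 | 4-hydroxy-3-iodobenzaldehyde | O=Cc1ccc(O)c(I)c1 | starting material
5 | 4-benzyloxy-3-iodobenzaldehyde | O=Cc1ccc(OCc2ccccc2)c(I)c1 | intermediate
6 | 2-(4-benzyloxy-3-iodophenyl)-1,3-dioxolane | Ic1cc(C2OCCO2)ccc1OCc1ccccc1 | intermediate
7 | [4-benzyloxy-2,6-bis(methoxymethoxy)phenyl]lithium | [Li]c1c(OCOC)cc(OCc2ccccc2)cc1OCOC | intermediate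
8 | [4-benzyloxy-2,6-bis(methoxymethoxy)phenyl]zinc chloride | Cl[Zn]c1c(OCOC)cc(OCc2ccccc2)cc1OCOC | intermediate
9 | 2-{4-benzyloxy-3-[4-benzyloxy-2,6-bis(methoxymethoxy)phenyl]phenyl}-1,3-dioxolane | COCOc1cc(OCc2ccccc2)cc(OCOC)c1-c1cc(C2OCCO2)ccc1OCc1ccccc1 | intermediate
10 | 4-benzyloxy-3-(4-benzyloxy-2,6-dihydroxyphenyl)benzaldehyde | O=Cc1ccc(OCc2ccccc2)c(-c2c(O)cc(OCc3ccccc3)cc2O)c1 | intermediate
11 | 4-benzyloxy-3-(4-benzyloxy-2,6-dihydroxy-3-iodophenyl)benzaldehyde | O=Cc1ccc(OCc2ccccc2)c(-c2c(O)cc(OCc3ccccc3)c(I)c2O)c1 | intermediate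
12 | 4-ethynylanisole | COc1ccc(C#C)cc1 | starting material
13 | 4-benzyloxy-3-{4-benzyloxy-2,6-dihydroxy-3-[3-(4-methoxyphenyl)prop-2-ynoyl]phenyl}benzaldehyde | O=Cc1ccc(OCc2ccccc2)c(-c2c(O)cc(OCc3ccccc3)c(C(=O)C#Cc3ccc(OC)cc3)c2O)c1 | intermediate
14 | 4-benzyloxy-3-{4-benzyloxy-3-[3-(diethylamino)-3-(4-methoxyphenyl)prop-2-enoyl]-2,6-dihydroxyphenyl}benzaldehyde (alkene geometry not defined) | O=Cc1ccc(OCc2ccccc2)c(-c2c(O)cc(OCc3ccccc3)c(C(=O)C=C(N(CC)CC)c3ccc(OC)cc3)c2O)c1 | intermediate
15 | 4-benzyloxy-3-[5-benzyloxy-7-hydroxy-2-(4-methoxyphenyl)-4-oxo-4H-chromen-8-yl]benzaldehyde | COc1ccc(-c2cc(=O)c3c(OCc4ccccc4)cc(O)c(-c4cc(C=O)ccc4OCc4ccccc4)c3o2)cc1 | intermediate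
16 | 4-benzyloxy-3-[5,7-bis(benzyloxy)-2-(4-methoxyphenyl)-4-oxo-4H-chromen-8-yl]benzaldehyde | COc1ccc(-c2cc(=O)c3c(OCc4ccccc4)cc(OCc4ccccc4)c(-c4cc(C=O)ccc4OCc4ccccc4)c3o2)cc1 | intermediate
17 | 2,4,6-trihydroxyacetophenone | CC(=O)c1c(O)cc(O)cc1O | starting material
18 | 1-[2,4-bis(benzyloxy)-6-hydroxyphenyl]ethanone | CC(=O)c1c(O)cc(OCc2ccccc2)cc1OCc1ccccc1 | intermediate
19 | tert-butyl 3-[2,4-bis(benzyloxy)-6-hydroxyphenyl]-3-oxopropanoate | CC(C)(C)OC(=O)CC(=O)c1c(O)cc(OCc2ccccc2)cc1OCc1ccccc1 | intermediate
20 | tert-butyl 2-[2,4-bis(benzyloxy)-6-hydroxybenzoyl]-3-{4-benzyloxy-3-[5,7-bis(benzyloxy)-2-(4-methoxyphenyl)-4-oxo-4H-chromen-8-yl]phenyl}prop-2-enoate (alkene geometry not defined) | COc1ccc(-c2cc(=O)c3c(OCc4ccccc4)cc(OCc4ccccc4)c(-c4cc(C=C(C(=O)OC(C)(C)C)C(=O)c5c(O)cc(OCc6ccccc6)cc5OCc5ccccc5)ccc4OCc4ccccc4)c3o2)cc1 | intermediate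
21 | tert-butyl (2S)-5,7-bis(benzyloxy)-2-{4-benzyloxy-3-[5,7-bis(benzyloxy)-2-(4-methoxyphenyl)-4-oxo-4H-chromen-8-yl]phenyl}-4-oxochromane-3-carboxylate (C3 not defined, keto and enol forms) | COc1ccc(-c2cc(=O)c3c(OCc4ccccc4)cc(OCc4ccccc4)c(-c4cc([C@@H]5C(C(=O)OC(C)(C)C)C(=O)c6c(OCc7ccccc7)cc(OCc7ccccc7)cc6O5)ccc4OCc4ccccc4)c3o2)cc1 | intermediate
22 | (2S)-5,7-bis(benzyloxy)-2-{4-benzyloxy-3-[5,7-bis(benzyloxy)-2-(4-methoxyphenyl)-4-oxo-4H-chromen-8-yl]phenyl}chroman-4-one | COc1ccc(-c2cc(=O)c3c(OCc4ccccc4)cc(OCc4ccccc4)c(-c4cc([C@@H]5CC(=O)c6c(OCc7ccccc7)cc(OCc7ccccc7)cc6O5)ccc4OCc4ccccc4)c3o2)cc1 | intermediate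
23 | 2,3-dihydropodocarpusflavone A, (2S)-2-{3-[5,7-dihydroxy-2-(4-methoxyphenyl)-4-oxo-4H-chromen-8-yl]-4-hydroxyphenyl}-5,7-dihydroxychroman-4-one | COc1ccc(-c2cc(=O)c3c(O)cc(O)c(-c4cc([C@@H]5CC(=O)c6c(O)cc(O)cc6O5)ccc4O)c3o2)cc1 | target

**Step count and risk**

Total step count: 14. Longest linear sequence: 10 steps (steps 1, 2, 5, 6, 7, 8, 9, 12, 13, 14, from phloroglucinol).

Steps most likely to fail:

Step 8 (carbonylative annulation). Oxidative addition into the electron-rich, doubly ortho-substituted iodide may be slow, so that loss of iodine, aminocarbonylation by diethylamine or direct alkyne coupling with closure to a benzofuran could compete. The fallback builds the same ynone without palladium and sets out from compound 9. A second directed ortho-lithiation of 9 (n-BuLi, TMEDA, THF, 0 °C) should take place at the ring carbon between OMOM and OBn, both such carbons being equivalent. The aryllithium is acylated with N-methoxy-N-methyl-3-(4-methoxyphenyl)prop-2-ynamide F1, itself made from compound 12 by deprotonation with n-BuLi and reaction with N-methoxy-N-methylcarbamoyl chloride. This should give the protected ynone 1-{6-benzyloxy-3-[2-benzyloxy-5-(1,3-dioxolan-2-yl)phenyl]-2,4-bis(methoxymethoxy)phenyl}-3-(4-methoxyphenyl)prop-2-yn-1-one F2. Treatment of F2 with TMSOTf and 2,2'-bipyridyl followed by water, as in step 6, frees the phenols and the aldehyde to give ynone 13, and diethylamine in ethanol at rt closes 13 through enaminone 14. The fallback comes back to the route at compound 15.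

Step 13 (enantioselective oxa-Michael closure and decarboxylation). Facial selectivity may be poor with the trioxygenated aroyl unit, a racemic background cyclisation may already run under the Knoevenagel conditions, or ring opening during the acidic decarboxylation may erode the configuration. The fallback sets out from compounds 16 and 18 and gives up catalyst control for resolution. Claisen–Schmidt condensation (KOH, EtOH–THF, rt) should give the 2'-hydroxychalcone (E)-1-[2,4-bis(benzyloxy)-6-hydroxyphenyl]-3-{4-benzyloxy-3-[5,7-bis(benzyloxy)-2-(4-methoxyphenyl)-4-oxo-4H-chromen-8-yl]phenyl}prop-2-en-1-one F3. Cyclisation with NaOAc in refluxing ethanol should give the racemic flavanone rac-5,7-bis(benzyloxy)-2-{4-benzyloxy-3-[5,7-bis(benzyloxy)-2-(4-methoxyphenyl)-4-oxo-4H-chromen-8-yl]phenyl}chroman-4-one F4. Preparative chromatography on a chiral stationary phase then delivers the 2S enantiomer, and the 2R enantiomer is racemised with base and recycled. The fallback comes back to the route at compound 22.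

Step 6 (removal of the MOM and acetal groups). The freed, very electron-rich resorcinol ring may be alkylated by the aldehyde-derived electrophile (intermolecular hydroxyalkylation), or the cleavage may stop at partly protected material. The fallback carries the formyl carbon as a nitrile through a plain acidic deprotection and sets out from compound 3. Commercial 4-hydroxy-3-iodobenzonitrile is benzylated (BnBr, K2CO3, DMF) to 4-benzyloxy-3-iodobenzonitrile F5. Negishi coupling of F5 with arylzinc chloride 8, made from 3 as in step 5, should give 4-benzyloxy-3-[4-benzyloxy-2,6-bis(methoxymethoxy)phenyl]benzonitrile F6. With no aldehyde present, HCl in MeOH–THF at 40 °C removes the MOM groups to give 4-benzyloxy-3-(4-benzyloxy-2,6-dihydroxyphenyl)benzonitrile F7. Reduction of F7 with i-Bu2AlH (4 equiv, CH2Cl2, −78 °C) and brief cold dilute acidic work-up hydrolyses the imine to the aldehyde. The fallback comes back to the route at compound 10.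

**Further compounds**

F1 | step 8 | N-methoxy-N-methyl-3-(4-methoxyphenyl)prop-2-ynamide | COc1ccc(C#CC(=O)N(C)OC)cc1
F2 | step 8 | 1-{6-benzyloxy-3-[2-benzyloxy-5-(1,3-dioxolan-2-yl)phenyl]-2,4-bis(methoxymethoxy)phenyl}-3-(4-methoxyphenyl)prop-2-yn-1-one | COCOc1cc(OCc2ccccc2)c(C(=O)C#Cc2ccc(OC)cc2)c(OCOC)c1-c1cc(C2OCCO2)ccc1OCc1ccccc1
F3 | step 13 | (E)-1-[2,4-bis(benzyloxy)-6-hydroxyphenyl]-3-{4-benzyloxy-3-[5,7-bis(benzyloxy)-2-(4-methoxyphenyl)-4-oxo-4H-chromen-8-yl]phenyl}prop-2-en-1-one | COc1ccc(-c2cc(=O)c3c(OCc4ccccc4)cc(OCc4ccccc4)c(-c4cc(/C=C/C(=O)c5c(O)cc(OCc6ccccc6)cc5OCc5ccccc5)ccc4OCc4ccccc4)c3o2)cc1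
F4 | step 13 | rac-5,7-bis(benzyloxy)-2-{4-benzyloxy-3-[5,7-bis(benzyloxy)-2-(4-methoxyphenyl)-4-oxo-4H-chromen-8-yl]phenyl}chroman-4-one | COc1ccc(-c2cc(=O)c3c(OCc4ccccc4)cc(OCc4ccccc4)c(-c4cc(C5CC(=O)c6c(OCc7ccccc7)cc(OCc7ccccc7)cc6O5)ccc4OCc4ccccc4)c3o2)cc1
F5 | step 6 | 4-benzyloxy-3-iodobenzonitrile | N#Cc1ccc(OCc2ccccc2)c(I)c1
F6 | step 6 | 4-benzyloxy-3-[4-benzyloxy-2,6-bis(methoxymethoxy)phenyl]benzonitrile | COCOc1cc(OCc2ccccc2)cc(OCOC)c1-c1cc(C#N)ccc1OCc1ccccc1
F7 | step 6 | 4-benzyloxy-3-(4-benzyloxy-2,6-dihydroxyphenyl)benzonitrile | N#Cc1ccc(OCc2ccccc2)c(-c2c(O)cc(OCc3ccccc3)cc2O)c1
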